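**Plan**
- **Cuts:** The retrosynthesis first cuts the C6–O bond, going back to a C9 silyl dienol ether. It then takes C9=O/C7=C8 back to the C8=C9 alkene and cuts the O4–C(=O)Ar ester bond. Last, C1–C10, C4–C5 and C4–O are cut together, which opens the bicycle to farnesyl diphosphate.
- **Enabling feature:** The fused cyclopentane (C1–C5) and cycloheptene (C1, C5–C10) contain an unbroken farnesane chain. The isopropyl-bearing carbinol C4, the methine C5 and the methyl-bearing quaternary C1 are the atoms through which a cyclase cation cascade travels.
- **Forward order:** Farnesol is converted to its diphosphate. One enzymatic step closes the seven-membered ring (C1–C10) and the five-membered ring (C4–C5) and adds water at C4. The silyl-protected 4-hydroxybenzoyl fragment is joined at O4, and the seven-membered ring is then oxidised at C9, C7=C8 and C6 in turn.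
- **Stereochemistry:** The enzyme sets C1 and C5 (trans fusion by anti addition across the 6E alkene) and C4 (water on the β face). C6 comes from α-face attack on the dienol ether, anti to the C1 methyl and the C4 aroyloxy group.

Key step: step 3

Convention: daucane numbering is used (C1 quaternary carbon with the angular methyl, C2, C3, C4 carbinol carbon with isopropyl, C5 ring-fusion methine, C6–C10 around the seven-membered ring, methyl on C8, C11 the isopropyl CH); β is the face of the C1 methyl.
Assumption: the enzyme-bound tertiary diphosphate 4 is drawn 3R by analogy with other cisoid cyclases, and this centre vanishes again without affecting 5; diphosphates are drawn as free acids and handled as ammonium salts.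

**Step 1**
Reactants: 1 (2E,6E)-farnesol
Product: 2 (2E,6E)-farnesyl bromide
Conditions: PBr3 (0.4 equiv), Et2O, 0 °C
Reagents that add atoms: phosphorus tribromide, BrP(Br)Br
Why: Bromination of a primary allylic alcohol with PBr3 (SN2 on the phosphite ester) at low temperature should proceed without allylic shift, so both E alkenes stay in place and no stereocentre is formed.

**Step 2**
Reactants: 2 (2E,6E)-farnesyl bromide
Product: 3 (2E,6E)-farnesyl diphosphate
Conditions: (n-Bu4N)3HP2O7, MeCN, rt; Dowex 50W-X8 (NH4+ form), NH4HCO3 buffer; cellulose chromatography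
Reagents that add atoms: tris(tetrabutylammonium) hydrogen diphosphate, CCCC[N+](CCCC)(CCCC)CCCC.CCCC[N+](CCCC)(CCCC)CCCC.CCCC[N+](CCCC)(CCCC)CCCC.OP([O-])(=O)OP([O-])([O-])=O
Why: SN2 displacement of a primary allylic halide by the soluble diphosphate trianion is the standard chemical diphosphorylation of prenols, and cation exchange gives the water-soluble ammonium salt that the enzyme accepts.

**Step 3**
Reactants: 3 (2E,6E)-farnesyl diphosphate
Product: 5 (1R,4R,5R)-dauc-8-en-4-ol (C1 methyl β, C4 hydroxyl β, C4 isopropyl α, H5 α, trans-fused), via (3R)-nerolidyl diphosphate 4 (not isolated)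
Conditions: recombinant daucane-forming, diphosphate-ionising sesquiterpene cyclase variant (expressed in E. coli), MgCl2 (10 mM), HEPES pH 7.5, DTT, glycerol, 30 °C, pentane overlay
Reagents that add atoms: water, O
Why: Proposed new method: the magnesium-bound diphosphate of 3 ionises and returns to the tertiary carbon to give enzyme-bound 4, whose cisoid re-ionisation delivers the 2Z allyl cation that the cis C8=C9 alkene of a seven-membered ring requires; its CH2 terminus (C10) is attacked by the methyl-bearing carbon of the central alkene (C1) while the distal alkene bonds through its CH carbon (C4) to C5, so that no free secondary cation arises, and a 1,2-hydride shift from C4 to C11 then places the charge on C4, where a bound water molecule adds. The closest known reaction type is daucane formation by diphosphate-ionising sesquiterpene cyclases such as the carotol-forming enzyme, which makes the same two bonds but lets a second hydride (C5 to C4) migrate before water adds at C5; only the halt after the first shift is new, and it is to be sought by genome mining or by active-site mutagenesis that moves the water-binding residues towards C4. The seven-membered ring closes in a 7-endo-trig mode (both carbons of the central alkene end up in the ring) and the five-membered ring in a 5-exo-trig mode (C11 stays outside). C1 and C5 are set together by anti addition across the 6E alkene, which places the C1 methyl and H5 trans, the fold imposed by the active-site contour decides which alkene face reacts and hence the absolute sense, and C4 is set by the position of the bound water on the β face, syn to the C1 methyl. The step needs 1,7-closure rather than 1,6-, 1,10- or 1,11-closure and hydration rather than proton loss; the substrate contributes the E geometry of the central alkene, the chain length that brings the distal alkene within reach of C5 and the tertiary nature of the C4 cation, and the rest depends on the protein.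

**Step 4**
Reactants: 6 4-hydroxybenzoic acid
Product: 8 4-(triisopropylsilyloxy)benzoic acid, via silyl ester 7 (not isolated)
Conditions: TIPSCl (2.3 equiv), imidazole, DMF, rt; then AcOH–THF–H2O, rt
Reagents that add atoms: triisopropylsilyl chloride, CC(C)[Si](Cl)(C(C)C)C(C)C
Why: Imidazole-promoted silylation caps both acidic oxygens, and the silyl ester, far more labile to aqueous acid than the hindered aryl silyl ether, should then be hydrolysed selectively.

**Step 5**
Reactants: 8 4-(triisopropylsilyloxy)benzoic acid
Product: 9 4-(triisopropylsilyloxy)benzoyl chloride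
Conditions: 1-chloro-N,N,2-trimethylpropenylamine, CH2Cl2, 0 °C → rt; used crude
Reagents that add atoms: 1-chloro-N,N,2-trimethylpropenylamine, CC(C)=C(Cl)N(C)C
Why: The α-chloroenamine converts carboxylic acids into acid chlorides under neutral conditions without releasing HCl, so the aryl silyl ether is not endangered.

**Step 6**
Reactants: 5 (1R,4R,5R)-dauc-8-en-4-ol; 9 4-(triisopropylsilyloxy)benzoyl chloride
Product: 11 dauc-8-en-4β-yl 4-(triisopropylsilyloxy)benzoate, via lithium alkoxide 10 (not isolated)
Conditions: n-BuLi, THF, −78 → 0 °C; then 9 (1.5 equiv), DMAP (cat.), 0 → 40 °C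
Reagents that add atoms: n-butyllithium, [Li]CCCC (lithium of 10 only)
Why: O-acylation of a preformed lithium alkoxide by an aroyl chloride with DMAP as acyl-transfer catalyst is the established route to esters of hindered tertiary alcohols; it avoids the acid that would dehydrate C4–OH towards C5 and touches only the O–H bond, so C4 keeps its configuration.

**Step 7**
Reactants: 11 dauc-8-en-4β-yl 4-(triisopropylsilyloxy)benzoate
Product: 13 9α-hydroxy-8αH-daucan-4β-yl 4-(triisopropylsilyloxy)benzoate (C8 methyl β, trans to the hydroxyl), via C9 alkylborane 12 (not isolated)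
Conditions: BH3·THF (1.5 equiv), THF, 0 °C → rt; then NaBO3·4H2O, THF–H2O, rt
Reagents that add atoms: sodium perborate, [Na+].[O-]OB=O; borane (as its THF complex), B (boron of 12 only)
Why: Hydroboration–oxidation places boron on the less substituted C9 by syn addition from the α face opposite the axial C1 methyl, the hindered electron-rich benzoate is inert to borane on this time scale, the mild perborate spares ester and aryl silyl ether, and both new centres (C8, C9) are erased in step 8.

**Step 8**
Reactants: 13 9α-hydroxy-8αH-daucan-4β-yl 4-(triisopropylsilyloxy)benzoate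
Product: 15 9-oxodauc-7-en-4β-yl 4-(triisopropylsilyloxy)benzoate, via C9 ketone 14 (not isolated)
Conditions: IBX (4 equiv), DMSO–fluorobenzene, 65 → 80 °C
Reagents that add atoms: none
Why: IBX oxidises the carbinol and then dehydrogenates the ketone through its more substituted enol (IBX dehydrogenation of ketones, known to run from the alcohol in one pot), and the double bond can enter only between C7 and C8 because C10 is flanked by the quaternary C1.

**Step 9**
Reactants: 15 9-oxodauc-7-en-4β-yl 4-(triisopropylsilyloxy)benzoate
Product: 17 9-(triisopropylsilyloxy)dauca-6,8-dien-4β-yl 4-(triisopropylsilyloxy)benzoate, via potassium dienolate 16 (not isolated)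
Conditions: KOt-Bu (1.2 equiv), THF, −78 → 0 °C; then TIPSOTf (1.5 equiv), Et3N, −78 °C
Reagents that add atoms: triisopropylsilyl trifluoromethanesulfonate, CC(C)[Si](OS(=O)(=O)C(F)(F)F)(C(C)C)C(C)C; potassium tert-butoxide, CC(C)(C)[O-].[K+] (potassium of 16 only)
Why: Under equilibrating conditions (the tert-butanol formed shuttles protons) an enone gives its linearly conjugated dienolate by loss of a γ proton from C6 rather than the less delocalised cross-conjugated one from the neopentyl C10, the hard silyl triflate traps it on oxygen (thermodynamic silyl dienol ether formation), and using the same silyl group as on the phenol makes any silyl exchange degenerate.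

**Step 10**
Reactants: 17 9-(triisopropylsilyloxy)dauca-6,8-dien-4β-yl 4-(triisopropylsilyloxy)benzoate
Product: 20 (1R,4R,5S,6S)-6-hydroxy-9-oxodauc-7-en-4-yl 4-hydroxybenzoate (6α-OH, 4β-aroyloxy; the target), via 6α,7α-epoxide 18 (not isolated), via aryl silyl ether 19 (not isolated)
Conditions: DMDO (1.1 equiv), acetone–CH2Cl2, −78 → −40 °C; concentrate cold; then HF·pyridine, pyridine–THF, 0 °C → rt
Reagents that add atoms: dimethyldioxirane, CC1(C)OO1
Why: In this vinylogous Rubottom oxidation the sterically sensitive dioxirane should take the cis-disubstituted, vinylogously activated C6=C7 bond rather than the tetrasubstituted silyloxy-flanked C8=C9 bond and approach from the α face (the β face is covered by the axial C1 methyl and by the C4 aroyloxy group, which is gauche to C6), after which fluoride-triggered collapse of the dienol ether breaks the allylic C7–O bond to leave the 6α-hydroxy enone and the same non-basic medium frees the phenol without inviting an acyl shift from O4 to O6.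

**Compound list**
1 | (2E,6E)-farnesol | CC(C)=CCC/C(C)=C/CC/C(C)=C/CO | starting material
2 | (2E,6E)-farnesyl bromide | CC(C)=CCC/C(C)=C/CC/C(C)=C/CBr | intermediate
3 | (2E,6E)-farnesyl diphosphate | CC(C)=CCC/C(C)=C/CC/C(C)=C/COP(O)(=O)OP(O)(O)=O | intermediate
4 | (3R,6E)-nerolidyl diphosphate (enzyme-bound) | C=C[C@@](C)(CC/C=C(\C)CCC=C(C)C)OP(O)(=O)OP(O)(O)=O | intermediate
5 | (1R,4R,5R)-dauc-8-en-4-ol | CC1=CC[C@@]2(C)CC[C@@](O)(C(C)C)[C@@H]2CC1 | intermediate
6 | 4-hydroxybenzoic acid | OC(=O)c1ccc(O)cc1 | starting material
7 | triisopropylsilyl 4-(triisopropylsilyloxy)benzoate | CC(C)[Si](C(C)C)(C(C)C)OC(=O)c1ccc(O[Si](C(C)C)(C(C)C)C(C)C)cc1 | intermediate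
8 | 4-(triisopropylsilyloxy)benzoic acid | OC(=O)c1ccc(O[Si](C(C)C)(C(C)C)C(C)C)cc1 | intermediate
9 | 4-(triisopropylsilyloxy)benzoyl chloride | ClC(=O)c1ccc(O[Si](C(C)C)(C(C)C)C(C)C)cc1 | intermediate
10 | lithium dauc-8-en-4β-olate | CC1=CC[C@@]2(C)CC[C@@]([O-])(C(C)C)[C@@H]2CC1.[Li+] | intermediate
11 | dauc-8-en-4β-yl 4-(triisopropylsilyloxy)benzoate | CC1=CC[C@@]2(C)CC[C@@](OC(=O)c3ccc(O[Si](C(C)C)(C(C)C)C(C)C)cc3)(C(C)C)[C@@H]2CC1 | intermediate
12 | 9α-boryl-8αH-daucan-4β-yl 4-(triisopropylsilyloxy)benzoate | C[C@@H]1[C@@H](B)C[C@@]2(C)CC[C@@](OC(=O)c3ccc(O[Si](C(C)C)(C(C)C)C(C)C)cc3)(C(C)C)[C@@H]2CC1 | intermediate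
13 | 9α-hydroxy-8αH-daucan-4β-yl 4-(triisopropylsilyloxy)benzoate | C[C@@H]1[C@@H](O)C[C@@]2(C)CC[C@@](OC(=O)c3ccc(O[Si](C(C)C)(C(C)C)C(C)C)cc3)(C(C)C)[C@@H]2CC1 | intermediate
14 | 9-oxo-8αH-daucan-4β-yl 4-(triisopropylsilyloxy)benzoate | C[C@@H]1C(=O)C[C@@]2(C)CC[C@@](OC(=O)c3ccc(O[Si](C(C)C)(C(C)C)C(C)C)cc3)(C(C)C)[C@@H]2CC1 | intermediate
15 | 9-oxodauc-7-en-4β-yl 4-(triisopropylsilyloxy)benzoate | CC1=CC[C@@H]2[C@](C)(CC[C@@]2(OC(=O)c2ccc(O[Si](C(C)C)(C(C)C)C(C)C)cc2)C(C)C)CC1=O | intermediate
16 | potassium 4β-[4-(triisopropylsilyloxy)benzoyloxy]dauca-6,8-dien-9-olate | CC1=C([O-])C[C@@]2(C)CC[C@@](OC(=O)c3ccc(O[Si](C(C)C)(C(C)C)C(C)C)cc3)(C(C)C)[C@@H]2C=C1.[K+] | intermediate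
17 | 9-(triisopropylsilyloxy)dauca-6,8-dien-4β-yl 4-(triisopropylsilyloxy)benzoate | CC1=C(O[Si](C(C)C)(C(C)C)C(C)C)C[C@@]2(C)CC[C@@](OC(=O)c3ccc(O[Si](C(C)C)(C(C)C)C(C)C)cc3)(C(C)C)[C@@H]2C=C1 | intermediate
18 | 6α,7α-epoxy-9-(triisopropylsilyloxy)dauc-8-en-4β-yl 4-(triisopropylsilyloxy)benzoate | CC1=C(O[Si](C(C)C)(C(C)C)C(C)C)C[C@@]2(C)CC[C@@](OC(=O)c3ccc(O[Si](C(C)C)(C(C)C)C(C)C)cc3)(C(C)C)[C@@H]2[C@H]4O[C@H]41 | intermediate
19 | 6α-hydroxy-9-oxodauc-7-en-4β-yl 4-(triisopropylsilyloxy)benzoate | CC1=C[C@H](O)[C@@H]2[C@](C)(CC[C@@]2(OC(=O)c2ccc(O[Si](C(C)C)(C(C)C)C(C)C)cc2)C(C)C)CC1=O | intermediate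
20 | (1R,4R,5S,6S)-6-hydroxy-9-oxodauc-7-en-4-yl 4-hydroxybenzoate | CC1=C[C@H](O)[C@@H]2[C@](C)(CC[C@@]2(OC(=O)c2ccc(O)cc2)C(C)C)CC1=O | target

**Step count:** 10 steps in total. The longest linear sequence is 8 steps (1, 2, 3, 6, 7, 8, 9, 10).

**Steps most likely to fail**

**Step 3.**
- **What may go wrong:** the cascade may run on (second hydride shift from C5, or proton loss to a diene) before water is captured at C4, or no variant with useful turnover may be found.
- **Fallback:** it sets out from 3 and returns at 5, keeps the enzymatic formation of C1–C10 and C4–C5, and moves the hydroxyl chemically.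
  - The known carotol-forming cyclase converts 3 into carotol F1, which has the same C1 configuration and its hydroxyl on C5.
  - SOCl2 in pyridine removes that hydroxyl with the anti H4 to give daucene F2.
  - NBS in aqueous acetone should engage the more nucleophilic tetrasubstituted C4=C5 alkene from the open α face. Water must then open the bromonium ion from the β face, and it should do so at C4 rather than at the neopentyl C5. This gives 5α-bromodauc-8-en-4β-ol F3 and puts the oxygen on the face that direct oxidants avoid.
  - Bu3SnH/AIBN replaces bromine by hydrogen, delivered anti to the C1 methyl, which should give the trans-fused 5.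

**Step 10.**
- **What may go wrong:** oxygen may be transferred to the electron-rich C8=C9 bond (hydroxylation at C8), or the two faces of C6 may not be discriminated well enough.
- **Fallback:** it sets out from 17 and returns at 19, replacing epoxidation by a cycloaddition that bonds to C6 and C9 at once.
  - Singlet oxygen (O2, tetraphenylporphyrin, visible light, CH2Cl2, −78 °C) should add across the cisoid cycloheptadiene on the α face. The β face carries the ring flap C1 with its axial methyl, which is 1,3-related to both termini. The product is the 6α,9α-endoperoxide F4.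
  - Thiourea in methanol reduces the O–O bond, and the resulting C9 hemiketal loses silanol to give 19.
  - 19 is then desilylated with HF·pyridine as in the second stage of step 10.

**Step 9.**
- **What may go wrong:** a C10 proton may be removed in competition with C6–H, leading to the cross-conjugated isomer, or alkoxide may attack the ester.
- **Fallback:** it sets out from 15 and returns at 19 without any silyl dienol ether.
  - Copper-catalysed vinylogous aerobic oxidation (Cu(OAc)2 cat., 1,1,3,3-tetramethylguanidine, air, DMSO, rt) works through a reversibly formed dienolate that takes up O2 at the γ carbon. Attack should again come from the α face, giving the 6α-hydroperoxide F5.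
  - PPh3 reduces F5 in the same pot to 19.

**Further compounds**
F1 | step 3 | carotol, (1R,4R,5S)-dauc-8-en-5-ol | CC1=CC[C@@]2(C)CC[C@H](C(C)C)[C@@]2(O)CC1
F2 | step 3 | daucene, (1R)-dauca-4,8-diene | CC1=CC[C@@]2(C)CCC(C(C)C)=C2CC1
F3 | step 3 | 5α-bromodauc-8-en-4β-ol | CC1=CC[C@@]2(C)CC[C@@](O)(C(C)C)[C@]2(Br)CC1
F4 | step 10 | 6α,9α-epidioxy-9β-(triisopropylsilyloxy)dauc-7-en-4β-yl 4-(triisopropylsilyloxy)benzoate | CC1=C[C@@H]2OO[C@@]1(O[Si](C(C)C)(C(C)C)C(C)C)C[C@@]3(C)CC[C@@](OC(=O)c4ccc(O[Si](C(C)C)(C(C)C)C(C)C)cc4)(C(C)C)[C@H]23
F5 | step 9 | 6α-hydroperoxy-9-oxodauc-7-en-4β-yl 4-(triisopropylsilyloxy)benzoate | CC1=C[C@H](OO)[C@@H]2[C@](C)(CC[C@@]2(OC(=O)c2ccc(O[Si](C(C)C)(C(C)C)C(C)C)cc2)C(C)C)CC1=O
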